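Remark on the chemistry: eudesmane numbering is used (ring A = C1, C2, C3, C4, C5, C10; ring B = C5 to C10; C11 = carbinol carbon on C7; C14 = methyl on C10; C15 = methyl on C4). β is the face of the C10 methyl group, α the opposite face. The side-chain epoxide has its two methyl groups cis, so it is read as the epoxide of tiglic acid, (2S,3R) in the acid.

## Analysis of the target

The target is a eudesmane diester: a trans-fused decalin whose ring A carries on C3 the ester of (2S,3R)-2,3-dimethyloxirane-2-carboxylic acid and on C4 a tertiary acetate, and whose ring B is a cyclohexenone with the C8 ketone, the C6=C7 double bond and a 2-hydroxypropan-2-yl group (C11) on C7. The ring stereocentres are C3, C4, C5 and C10: H5 (α) and the C10 methyl (β) are trans, the C4 methyl is β and axial, syn to the C10 methyl, and the oxygens on C3 (β) and C4 (α) are trans and both equatorial; two further centres lie in the epoxide. Sensitive parts are the trisubstituted epoxide, the two esters on neighbouring oxygens (acyl migration once one hydroxyl is free), the tertiary carbinol next to the enone (retro-aldol in its saturated precursor) and H5, which is γ to the enone. The hard points are the all-carbon quaternary C10, which must be set in the absolute sense without a neighbouring heteroatom, the tertiary C4 oxygen with its methyl in the crowded axial position, and the need to tell apart the C3 and C8 carbonyl groups. The strategy rests on ring A: with oxygen on C3, a methyl on C4 and the methyl-bearing C10 para to C3, it is the dearomatised form of a 2,4-dimethylphenol, and C9 lies α to the C8 carbonyl, so C9–C10 and ring B can be formed by attack of the para carbon of that phenol on an electrophilic C9.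

## Retrosynthetic reasoning

The C11–O bond and the C6=C7 double bond of target 38 are taken back together to the C7=C11 isopropylidene ketone 36. An ene-type photooxygenation shifts the double bond to C6=C7 while placing oxygen on C11 (hydroperoxide 37, then O–O reduction). A dehydrogenation of the saturated C8 ketone was not chosen, because enolisation would have to go towards the crowded C7 in the presence of the enolisable C9.

The alkene of 36 comes from the tertiary carbinol 35 by elimination towards C7, and 35 from its silyl ether 34. Keeping C11 saturated and silylated until ring A is finished means that only the alkene being worked on is present during the hydrogenation and hydrogen-atom-transfer steps. The same bulky group is the control element of the ring closure.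

The C3 ester bond of 34 is cut to alcohol 28 and epoxy acid 32. The epoxide centres are set on the small fragment by reagent control (tiglic acid 29, allylic alcohol 30, epoxy alcohol 31), not on a hindered ester where no control is available.

Alcohol 28 goes back to the α-acetoxy ketone 27 (axial hydride delivery) and 27 to the tertiary ketol 26. Acetylating before the reduction uses the only free hydroxyl present at that stage.

The C4–O and C5–H bonds of 26 are cut together to enone 24. A reductive α-hydroxylation must deliver H to C5 and O to C4, both from the α face, and so sets the trans ring fusion and the C4 configuration in one step.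

Enone 24 comes from the cross-conjugated dienone 23 by saturation of the less substituted C1=C2 bond.

Dienone 23 is cut at C9–C10 to the phenolic diazoketone 22. This is the only bond in the skeleton whose cleavage turns ring A into a flat aromatic ring that already holds C15, the C3 oxygen and C14 in the right places. It also leaves a single stereocentre, C7, to direct the quaternary C10. The forward reaction has to achieve para attack of the phenol on an acid-activated C9 with loss of N2.

Diazoketone 22 comes from its aryl silyl ether 21, and 21 from acid 19 by one-carbon homologation through acid chloride 20. The phenol is released last, because a free phenol would interfere with acid activation.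

Acid 19 is the silyl ether of hydroxy acid 17, which comes from imide 15 by auxiliary removal (peroxy acid 16). The tertiary carbinol of 15 is made by Markovnikov hydration of the isopropenyl group of 14.

The C6–C7 bond of 14 is cut to benzylic bromide 8 and the dienolate 13 of the senecioyl imide 12, made from auxiliary 9 and acid chloride 10. The dienolate is preferred to a saturated β-silyloxy enolate, which would be neopentyl-hindered at its reacting carbon and open to β-elimination of silanolate.

Bromide 8 goes back through alcohol 7 and diol 6 to the phenolic acid 5, made from 2,6-dimethylbenzoic acid 1 by nitration (2), reduction (3) and diazonium hydrolysis (4).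

## Alternatives that were turned down

Alternative 1: The C10–methyl and C5–C6 bonds are cut on a preformed ring A, leading back to 3-(but-3-en-1-yl)cyclohex-2-en-1-one A2, whose carbonyl carbon becomes C4. In the forward step Me3Al transfers methyl to C10 under Cu(O2CC4H3S) (monovalent copper) and a chiral phosphoramidite, and the aluminium enolate, activated with MeLi, is alkylated at C5 by ClCH2OCH2Ph to give ketone A1.

- For: the quaternary C10 is set by a catalyst in one operation, and C5 is fixed relative to it at once.
- Against: A1 is ring A only. It lacks the C3 oxygen and the C4 methyl. A methyl nucleophile would attack the C4 ketone from the equatorial side, away from the axial C10 methyl, which gives the wrong C4 epimer. Ring B, the C8 ketone and the C7 side chain must all still be built from the two arms. Alkylation of hindered aluminium enolates is capricious.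
- Comparison: alternative 1 is stronger on direct absolute control of C10 and on fixing the trans C5/C10 relation early. The chosen strategy delivers all fifteen skeletal carbons and the C3, C8 and C11 oxygens at the ring closure, so far fewer carbon–carbon bonds remain afterwards.

Alternative 2: The C5–C10 bond is cut to open both rings into a ten-membered germacrane ring. In the forward step CF3CO2H or BF3·OEt2 protonates C1, the C4=C5 alkene closes onto the C10 cation, and the C4 cation is quenched by a 1,2-hydride shift from a silyloxy-bearing C3, giving the trans-fused dione A3.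

- For: it is biomimetic; both rings, the trans fusion, the C3 and C8 ketones and the C7=C11 alkene arise in one step, and A3 is already close to the point where the chosen end game starts.
- Against: the ten-membered triene with two E trisubstituted alkenes is harder to make than the product rings. Absolute control must be relayed from one stereocentre through the fold of a flexible macrocycle. Acid can start at other alkenes. C4 arrives as a CH centre, so the tertiary oxygen must still be introduced by enolate oxidation next to a second enolisable ketone.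
- Comparison: alternative 2 is stronger in step economy after the cyclisation and in setting the ring fusion in the key step. The chosen strategy offers a cyclisation precursor made by a short run of robust reactions, and it builds the C4 oxygenation into the ring A enone reduction.

Alternative 3: The C7–C8 and O–C11 bonds of isoxazoline A4 are cut (retro 1,3-dipolar cycloaddition), leading to the ring A aldoxime A5, which has a CH2CH=NOH arm on C10 and a prenyl arm on C5. In the forward step NaOCl oxidises the oxime to the nitrile oxide, which adds across the C7=C11 alkene, closing ring B and the isoxazoline.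

- For: the C11 oxygen and the C8 carbonyl arrive masked in the ring-forming step, with no dehydration and re-oxidation detour. The ring A stereocentres are already secured, and conditions are mild.
- Against: A5 already holds all four ring stereocentres, including the quaternary C10 and the tertiary acetate, with two different arms on adjacent carbons. The hardest problems are pushed into its preparation. Nitrile oxides add slowly to trisubstituted alkenes and dimerise. C6=C7 would still need a dehydrogenation next to the crowded C7.
- Comparison: alternative 3 is stronger in functional-group economy on ring B. The chosen strategy creates the quaternary centre and ring B together from a flat aromatic precursor and relies on substrate control afterwards.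

Key step: step 14

## Route

Step 1
Reactants: 1 2,6-dimethylbenzoic acid
Product: 2 2,6-dimethyl-3-nitrobenzoic acid
Conditions: HNO3, H2SO4, 0 °C
Reagents that add atoms: nitric acid O[N+](=O)[O-]
Why: Electrophilic aromatic nitration; C3 is ortho to one methyl, para to the other and meta to the carboxyl group, so all three substituents direct to the same position.

Step 2
Reactants: 2 2,6-dimethyl-3-nitrobenzoic acid
Product: 3 3-amino-2,6-dimethylbenzoic acid
Conditions: H2 (1 atm), Pd/C, MeOH, rt
Reagents that add atoms: none
Why: Catalytic hydrogenation of an aryl nitro group to the aniline; nothing else in the molecule is reducible under these conditions.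

Step 3
Reactants: 3 3-amino-2,6-dimethylbenzoic acid
Product: 5 3-hydroxy-2,6-dimethylbenzoic acid, via diazonium hydrogen sulfate 4 (not isolated)
Conditions: NaNO2, aq. H2SO4, 0 °C; then 40% aq. H2SO4, 100 °C
Reagents that add atoms: sodium nitrite [Na+].[O-]N=O (nitrogen of 4); sulfuric acid OS(=O)(=O)O (counter-ion of 4); water O (phenol oxygen of 5)
Why: Diazotisation and thermal hydrolysis of the arenediazonium salt in hot dilute acid (phenol synthesis through the diazonium salt); the carboxyl group is inert.

Step 4
Reactants: 5 3-hydroxy-2,6-dimethylbenzoic acid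
Product: 6 3-(hydroxymethyl)-2,4-dimethylphenol
Conditions: BH3·THF, THF, 0 °C → reflux; then MeOH, aq. HCl
Reagents that add atoms: none
Why: Borane reduces carboxylic acids chemoselectively, including 2,6-disubstituted benzoic acids; the phenol is only borylated and is released on work-up.

Step 5
Reactants: 6 3-(hydroxymethyl)-2,4-dimethylphenol
Product: 7 {2,6-dimethyl-3-[(triisopropylsilyl)oxy]phenyl}methanol
Conditions: TIPSCl (1.05 equiv), DBU, CH2Cl2, 0 °C
Reagents that add atoms: triisopropylsilyl chloride CC(C)[Si](Cl)(C(C)C)C(C)C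
Why: The amidine base deprotonates only the phenol, and the phenoxide is silylated far faster than the neutral benzylic alcohol flanked by two ortho methyl groups. The triisopropylsilyl aryl ether should withstand the enolate, hydroperoxide and acylation steps and is later cleaved by buffered fluoride.

Step 6
Reactants: 7 {2,6-dimethyl-3-[(triisopropylsilyl)oxy]phenyl}methanol
Product: 8 [3-(bromomethyl)-2,4-dimethylphenoxy]triisopropylsilane
Conditions: CBr4, PPh3, CH2Cl2, 0 °C
Reagents that add atoms: carbon tetrabromide BrC(Br)(Br)Br
Why: Appel reaction; neutral conditions and SN2 displacement at a benzylic carbon leave the aryl silyl ether untouched.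

Step 7
Reactants: 9 (4R)-4-benzyl-1,3-oxazolidin-2-one; 10 3-methylbut-2-enoyl chloride
Product: 12 (4R)-4-benzyl-3-(3-methylbut-2-enoyl)-1,3-oxazolidin-2-one, via lithium oxazolidinide 11 (not isolated)
Conditions: n-BuLi, THF, −78 °C; then 10, −78 → 0 °C
Reagents that add atoms: n-butyllithium [Li]CCCC (lithium of 11 only)
Why: N-acylation of the lithiated oxazolidinone; the preformed lithium amide at low temperature avoids the vinylketene pathway that amine bases open for this enoyl chloride.

Step 8
Reactants: 12 (4R)-4-benzyl-3-(3-methylbut-2-enoyl)-1,3-oxazolidin-2-one; 8 [3-(bromomethyl)-2,4-dimethylphenoxy]triisopropylsilane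
Product: 14 (4R)-4-benzyl-3-[(2R)-2-({2,6-dimethyl-3-[(triisopropylsilyl)oxy]phenyl}methyl)-3-methylbut-3-enoyl]-1,3-oxazolidin-2-one, via sodium dienolate 13 (not isolated)
Conditions: NaN(SiMe3)2 (0.98 equiv), THF, −78 °C; then 8, −78 → −40 °C; AcOH quench at −78 °C
Reagents that add atoms: sodium bis(trimethylsilyl)amide C[Si](C)(C)[N-][Si](C)(C)C.[Na+] (sodium of 13 only)
Why: Deconjugative Evans alkylation: γ-deprotonation gives the chelated Z-dienolate 13, which reacts at its α-carbon with the benzylic bromide on the face away from the benzyl group of the (R)-auxiliary, setting C7 as R. A slight deficit of base and a cold acidic quench should prevent the product from sliding back into conjugation.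

Step 9
Reactants: 14 (4R)-4-benzyl-3-[(2R)-2-({2,6-dimethyl-3-[(triisopropylsilyl)oxy]phenyl}methyl)-3-methylbut-3-enoyl]-1,3-oxazolidin-2-one
Product: 15 (4R)-4-benzyl-3-[(2R)-2-({2,6-dimethyl-3-[(triisopropylsilyl)oxy]phenyl}methyl)-3-hydroxy-3-methylbutanoyl]-1,3-oxazolidin-2-one
Conditions: Co(acac)2 (cat.), PhSiH3, O2 (1 atm), THF, rt
Reagents that add atoms: dioxygen O=O
Why: Mukaiyama hydration: hydrogen-atom transfer from a cobalt hydride to the 1,1-disubstituted alkene gives the tertiary C11 radical, which is trapped by O2, so the hydroxyl ends on C11 (Markovnikov) and C7 is not touched.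

Step 10
Reactants: 15 (4R)-4-benzyl-3-[(2R)-2-({2,6-dimethyl-3-[(triisopropylsilyl)oxy]phenyl}methyl)-3-hydroxy-3-methylbutanoyl]-1,3-oxazolidin-2-one
Product: 17 (2R)-2-({2,6-dimethyl-3-[(triisopropylsilyl)oxy]phenyl}methyl)-3-hydroxy-3-methylbutanoic acid, via peroxy acid 16 (not isolated)
Conditions: LiOH, H2O2, THF/H2O, 0 °C; then aq. Na2SO3; acidify to pH 3
Reagents that add atoms: hydrogen peroxide OO
Why: Hydroperoxide cleavage of the N-acyl oxazolidinone at the exocyclic carbonyl; the hydroperoxide anion is nucleophilic but weakly basic, so C7 should not epimerise and the tertiary aldol should not fragment at 0 °C. Sulfite reduces peroxy acid 16, and auxiliary 9 is recovered.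

Step 11
Reactants: 17 (2R)-2-({2,6-dimethyl-3-[(triisopropylsilyl)oxy]phenyl}methyl)-3-hydroxy-3-methylbutanoic acid
Product: 19 (2R)-3-[(tert-butyldimethylsilyl)oxy]-2-({2,6-dimethyl-3-[(triisopropylsilyl)oxy]phenyl}methyl)-3-methylbutanoic acid, via silyl ester 18 (not isolated)
Conditions: TBSOTf (3 equiv), 2,6-lutidine, CH2Cl2, 0 °C → rt; then AcOH, THF/H2O, rt
Reagents that add atoms: tert-butyldimethylsilyl trifluoromethanesulfonate CC(C)(C)[Si](C)(C)OS(=O)(=O)C(F)(F)F
Why: The silyl triflate silylates both the hindered tertiary alcohol and the acid; the silyl ester of 18 is hydrolysed under mild aqueous acid that leaves the tertiary alkyl and the aryl silyl ethers intact.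

Step 12
Reactants: 19 (2R)-3-[(tert-butyldimethylsilyl)oxy]-2-({2,6-dimethyl-3-[(triisopropylsilyl)oxy]phenyl}methyl)-3-methylbutanoic acid
Product: 21 (3R)-4-[(tert-butyldimethylsilyl)oxy]-1-diazo-3-({2,6-dimethyl-3-[(triisopropylsilyl)oxy]phenyl}methyl)-4-methylpentan-2-one, via acid chloride 20 (not isolated)
Conditions: Me2C=C(Cl)NMe2, CH2Cl2, 0 °C → rt; then CH2N2 (excess), Et2O, 0 °C
Reagents that add atoms: diazomethane C=[N+]=[N-]; 1-chloro-N,N,2-trimethylprop-1-en-1-amine CC(C)=C(Cl)N(C)C (chlorine of 20 only)
Why: The α-chloroenamine (Ghosez reagent) forms the acid chloride without releasing HCl, so both silyl ethers survive; acylation of diazomethane (first stage of the Arndt–Eistert sequence) then gives the diazoketone, a second equivalent of diazomethane taking up the HCl.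

Step 13
Reactants: 21 (3R)-4-[(tert-butyldimethylsilyl)oxy]-1-diazo-3-({2,6-dimethyl-3-[(triisopropylsilyl)oxy]phenyl}methyl)-4-methylpentan-2-one
Product: 22 (3R)-4-[(tert-butyldimethylsilyl)oxy]-1-diazo-3-[(3-hydroxy-2,6-dimethylphenyl)methyl]-4-methylpentan-2-one
Conditions: Bu4NF, AcOH, THF, 0 °C
Reagents that add atoms: none
Why: Fluoride cleaves an aryl silyl ether much faster than a tertiary alkyl silyl ether; the acetic acid buffer keeps the medium too weakly basic to enolise C7 and too weakly acidic to protonate the diazo group.

Step 14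
Reactants: 22 (3R)-4-[(tert-butyldimethylsilyl)oxy]-1-diazo-3-[(3-hydroxy-2,6-dimethylphenyl)methyl]-4-methylpentan-2-one
Product: 23 11-[(tert-butyldimethylsilyl)oxy]-7αH,10β-eudesma-1,4-diene-3,8-dione (C7 side chain β, cis to the C10 methyl)
Conditions: CF3CO2H, CH2Cl2, −20 °C, minutes; then aq. NaHCO3
Reagents that add atoms: none
Why: CF3CO2H protonates the diazo carbon C9 to an α-keto diazonium ion; the phenol attacks it through C10, the carbon para to the hydroxyl, displacing N2 in an SN2-like step, and loss of the phenolic proton leaves the 4,4-disubstituted cyclohexa-2,5-dienone. The closest known reaction type is the acid-promoted intramolecular para-alkylation of phenols by diazoketones, which gives spiro and fused cyclohexadienones. Ring B closes in a 6-exo-tet mode (C5, C6, C7, C8, C9, C10 in the ring, N2 leaving outside it). The only new stereocentre, C10, is controlled by C7: in the chair-like transition state C7 and C9 lie on the same face of the arene and the bulky 2-silyloxypropan-2-yl group sits equatorial, which forces the C10 methyl cis to the C7 substituent (10β from 7R). The step needs para over ortho attack; closure onto C4 would also form a six-membered ring but gives a less stable linearly conjugated dienone from the less nucleophilic position. It also needs carbon attack to outrun capture of the diazonium ion by trifluoroacetate or by the ether oxygen on C11, which the intramolecular geometry and the shielding of that oxygen by the silyl group and two methyl groups should secure. Short contact at low temperature should avoid dienone–phenol rearrangement and loss of the tertiary silyl ether, and any C10 epimer should be separable here, before C7 is erased.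

Step 15
Reactants: 23 11-[(tert-butyldimethylsilyl)oxy]-7αH,10β-eudesma-1,4-diene-3,8-dione
Product: 24 11-[(tert-butyldimethylsilyl)oxy]-7αH,10β-eudesm-4-ene-3,8-dione
Conditions: RhCl(PPh3)3 (cat.), H2 (1 atm), benzene/EtOH, rt
Reagents that add atoms: none
Why: Homogeneous hydrogenation with RhCl(PPh3)3 saturates the disubstituted C1=C2 bond of a cross-conjugated dienone and leaves the tetrasubstituted C4=C5 bond and both ketones, as in the steroid 1,4-dien-3-one series.

Step 16
Reactants: 24 11-[(tert-butyldimethylsilyl)oxy]-7αH,10β-eudesm-4-ene-3,8-dione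
Product: 26 11-[(tert-butyldimethylsilyl)oxy]-4α-hydroxy-5α,7αH-eudesmane-3,8-dione (4β-methyl), via C4 hydroperoxide 25 (not isolated)
Conditions: Mn(dpm)3 (cat.), PhSiH3, O2 (1 atm), i-PrOH/CH2Cl2, 0 °C; then P(OEt)3
Reagents that add atoms: dioxygen O=O
Why: Mukaiyama-type reductive α-hydroxylation of an enone: a manganese hydride transfers hydrogen to the β-carbon C5, the C4 α-keto radical is trapped by O2, and the phosphite reduces hydroperoxide 25. Both the hydrogen at C5 and the oxygen at C4 should enter from the α face, away from the axial C10 methyl, giving the trans ring fusion and the equatorial 4α-hydroxyl with the C4 methyl axial.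

Step 17
Reactants: 26 11-[(tert-butyldimethylsilyl)oxy]-4α-hydroxy-5α,7αH-eudesmane-3,8-dione
Product: 27 4α-acetoxy-11-[(tert-butyldimethylsilyl)oxy]-5α,7αH-eudesmane-3,8-dione
Conditions: Ac2O, DMAP, Et3N, CH2Cl2, rt → 40 °C
Reagents that add atoms: acetic anhydride CC(=O)OC(C)=O
Why: DMAP-catalysed acyl transfer acetylates tertiary alcohols; the equatorial ketol hydroxyl is the only free hydroxyl and sits next to a planar carbonyl carbon.

Step 18
Reactants: 27 4α-acetoxy-11-[(tert-butyldimethylsilyl)oxy]-5α,7αH-eudesmane-3,8-dione
Product: 28 4α-acetoxy-11-[(tert-butyldimethylsilyl)oxy]-3β-hydroxy-5α,7αH-eudesman-8-one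
Conditions: NaBH4, MeOH/CH2Cl2, −78 → −40 °C; AcOH quench at −40 °C
Reagents that add atoms: none
Why: Borohydride reduction; the α-acetoxy ketone C3 is the more electrophilic carbonyl and is open to axial attack from the α face (only axial hydrogens on C1 and C5), whereas C8 is shielded by the axial C10 methyl and the C7 substituent. Axial hydride delivery gives the equatorial 3β-alcohol, and the low temperature and acidic quench are meant to suppress 1,2-acetyl migration.

Step 19
Reactants: 29 tiglic acid, (E)-2-methylbut-2-enoic acid
Product: 30 (E)-2-methylbut-2-en-1-ol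
Conditions: LiAlH4, Et2O, 0 °C
Reagents that add atoms: none
Why: 1,2-reduction of the conjugated acid by LiAlH4; the trisubstituted alkene and its E geometry are retained.

Step 20
Reactants: 30 (E)-2-methylbut-2-en-1-ol
Product: 31 [(2R,3R)-2,3-dimethyloxiran-2-yl]methanol
Conditions: Ti(OiPr)4 (cat.), D-(−)-diethyl tartrate, t-BuOOH, 4 Å MS, CH2Cl2, −20 °C
Reagents that add atoms: tert-butyl hydroperoxide CC(C)(C)OO
Why: Sharpless asymmetric epoxidation; with the D-(−)-tartrate the E allylic alcohol should give the (2R,3R)-epoxy alcohol, the cis relation of the two methyl groups following from the E alkene.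

Step 21
Reactants: 31 [(2R,3R)-2,3-dimethyloxiran-2-yl]methanol
Product: 32 (2S,3R)-2,3-dimethyloxirane-2-carboxylic acid
Conditions: RuCl3·xH2O (cat.), NaIO4, MeCN/EtOAc/H2O, rt
Reagents that add atoms: sodium periodate [Na+].[O-]I(=O)(=O)=O
Why: RuO4 generated in the flask oxidises the primary alcohol to the acid without opening the epoxide; no stereocentre is touched (the C2 descriptor changes only through the priority rules).

Step 22
Reactants: 32 (2S,3R)-2,3-dimethyloxirane-2-carboxylic acid; 28 4α-acetoxy-11-[(tert-butyldimethylsilyl)oxy]-3β-hydroxy-5α,7αH-eudesman-8-one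
Product: 34 4α-acetoxy-11-[(tert-butyldimethylsilyl)oxy]-8-oxo-5α,7αH-eudesman-3β-yl (2S,3R)-2,3-dimethyloxirane-2-carboxylate, via mixed anhydride 33 (not isolated)
Conditions: 2,4,6-trichlorobenzoyl chloride, Et3N, THF, rt; then 28, DMAP, toluene, rt → 40 °C
Reagents that add atoms: 2,4,6-trichlorobenzoyl chloride O=C(Cl)c1c(Cl)cc(Cl)cc1Cl (aroyl group of 33 only)
Why: Yamaguchi esterification through mixed anhydride 33 and the acylpyridinium ion, suited to a hindered secondary alcohol and an α-quaternary acid; the non-acidic conditions preserve the epoxide.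

Step 23
Reactants: 34 4α-acetoxy-11-[(tert-butyldimethylsilyl)oxy]-8-oxo-5α,7αH-eudesman-3β-yl (2S,3R)-2,3-dimethyloxirane-2-carboxylate
Product: 35 4α-acetoxy-11-hydroxy-8-oxo-5α,7αH-eudesman-3β-yl (2S,3R)-2,3-dimethyloxirane-2-carboxylate
Conditions: HF·pyridine, pyridine, THF, 0 °C → rt
Reagents that add atoms: none
Why: Buffered HF·pyridine cleaves the tertiary silyl ether; the electron-poor α,β-epoxy ester and the acetate should tolerate it, and the non-basic medium avoids retro-aldol of the β-hydroxy ketone.

Step 24
Reactants: 35 4α-acetoxy-11-hydroxy-8-oxo-5α,7αH-eudesman-3β-yl (2S,3R)-2,3-dimethyloxirane-2-carboxylate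
Product: 36 4α-acetoxy-8-oxo-5α-eudesm-7(11)-en-3β-yl (2S,3R)-2,3-dimethyloxirane-2-carboxylate
Conditions: Burgess reagent (MeO2CN−SO2N+Et3), toluene, 50 °C; then DBU, CH2Cl2, rt
Reagents that add atoms: none
Why: Burgess dehydration of the tertiary alcohol through its sulfamate (syn elimination), with the acidic C7 hydrogen removed to give the conjugated alkene; DBU moves any isopropenyl isomer into conjugation through the dienolate.

Step 25
Reactants: 36 4α-acetoxy-8-oxo-5α-eudesm-7(11)-en-3β-yl (2S,3R)-2,3-dimethyloxirane-2-carboxylate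
Product: 38 4α-acetoxy-11-hydroxy-8-oxo-5α-eudesm-6-en-3β-yl (2S,3R)-2,3-dimethyloxirane-2-carboxylate, via C11 hydroperoxide 37 (not isolated)
Conditions: O2, hν (visible), tetraphenylporphyrin (cat.), CH2Cl2, −20 °C; then PPh3, rt
Reagents that add atoms: dioxygen O=O
Why: Schenck ene reaction: singlet oxygen bonds to the β-carbon C11 of the s-cis-locked enone and takes the allylic hydrogen from C6, the alkyl group geminal to the carbonyl on C7 (gem selectivity of α,β-unsaturated carbonyl compounds), which shifts the double bond to C6=C7. The phosphine reduces hydroperoxide 37 to the tertiary alcohol without touching the epoxide; no stereocentre is involved.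

## Compound list

1 | 2,6-dimethylbenzoic acid | Cc1cccc(C)c1C(=O)O | starting material
2 | 2,6-dimethyl-3-nitrobenzoic acid | Cc1c([N+](=O)[O-])ccc(C)c1C(=O)O | intermediate
3 | 3-amino-2,6-dimethylbenzoic acid | Cc1c(N)ccc(C)c1C(=O)O | intermediate
4 | 3-carboxy-2,4-dimethylbenzenediazonium hydrogen sulfate | Cc1c([N+]#N)ccc(C)c1C(=O)O.OS(=O)(=O)[O-] | intermediate (not isolated)
5 | 3-hydroxy-2,6-dimethylbenzoic acid | Cc1c(O)ccc(C)c1C(=O)O | intermediate
6 | 3-(hydroxymethyl)-2,4-dimethylphenol | Cc1c(O)ccc(C)c1CO | intermediate
7 | {2,6-dimethyl-3-[(triisopropylsilyl)oxy]phenyl}methanol | Cc1c(O[Si](C(C)C)(C(C)C)C(C)C)ccc(C)c1CO | intermediate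
8 | [3-(bromomethyl)-2,4-dimethylphenoxy]triisopropylsilane | Cc1c(O[Si](C(C)C)(C(C)C)C(C)C)ccc(C)c1CBr | intermediate
9 | (4R)-4-benzyl-1,3-oxazolidin-2-one | O=C1N[C@H](Cc2ccccc2)CO1 | starting material
10 | 3-methylbut-2-enoyl chloride | CC(C)=CC(=O)Cl | starting material
11 | lithium salt of 9 (N-lithiated oxazolidinone) | [Li+].O=C1[N-][C@H](Cc2ccccc2)CO1 | intermediate (not isolated)
12 | (4R)-4-benzyl-3-(3-methylbut-2-enoyl)-1,3-oxazolidin-2-one | CC(C)=CC(=O)N1[C@H](Cc2ccccc2)COC1=O | intermediate
13 | sodium Z-dienolate of 12 | [Na+].C=C(C)/C=C(\[O-])N1[C@H](Cc2ccccc2)COC1=O | intermediate (not isolated)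
14 | (4R)-4-benzyl-3-[(2R)-2-({2,6-dimethyl-3-[(triisopropylsilyl)oxy]phenyl}methyl)-3-methylbut-3-enoyl]-1,3-oxazolidin-2-one | Cc1c(O[Si](C(C)C)(C(C)C)C(C)C)ccc(C)c1C[C@H](C(C)=C)C(=O)N1[C@H](Cc2ccccc2)COC1=O | intermediate
15 | (4R)-4-benzyl-3-[(2R)-2-({2,6-dimethyl-3-[(triisopropylsilyl)oxy]phenyl}methyl)-3-hydroxy-3-methylbutanoyl]-1,3-oxazolidin-2-one | Cc1c(O[Si](C(C)C)(C(C)C)C(C)C)ccc(C)c1C[C@H](C(C)(C)O)C(=O)N1[C@H](Cc2ccccc2)COC1=O | intermediate
16 | (2R)-2-({2,6-dimethyl-3-[(triisopropylsilyl)oxy]phenyl}methyl)-3-hydroxy-3-methylbutaneperoxoic acid | Cc1c(O[Si](C(C)C)(C(C)C)C(C)C)ccc(C)c1C[C@H](C(C)(C)O)C(=O)OO | intermediate (not isolated)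
17 | (2R)-2-({2,6-dimethyl-3-[(triisopropylsilyl)oxy]phenyl}methyl)-3-hydroxy-3-methylbutanoic acid | Cc1c(O[Si](C(C)C)(C(C)C)C(C)C)ccc(C)c1C[C@H](C(C)(C)O)C(=O)O | intermediate
18 | tert-butyldimethylsilyl ester of 19 | Cc1c(O[Si](C(C)C)(C(C)C)C(C)C)ccc(C)c1C[C@H](C(C)(C)O[Si](C)(C)C(C)(C)C)C(=O)O[Si](C)(C)C(C)(C)C | intermediate (not isolated)
19 | (2R)-3-[(tert-butyldimethylsilyl)oxy]-2-({2,6-dimethyl-3-[(triisopropylsilyl)oxy]phenyl}methyl)-3-methylbutanoic acid | Cc1c(O[Si](C(C)C)(C(C)C)C(C)C)ccc(C)c1C[C@H](C(C)(C)O[Si](C)(C)C(C)(C)C)C(=O)O | intermediate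
20 | acid chloride of 19 | Cc1c(O[Si](C(C)C)(C(C)C)C(C)C)ccc(C)c1C[C@H](C(C)(C)O[Si](C)(C)C(C)(C)C)C(=O)Cl | intermediate (not isolated)
21 | (3R)-4-[(tert-butyldimethylsilyl)oxy]-1-diazo-3-({2,6-dimethyl-3-[(triisopropylsilyl)oxy]phenyl}methyl)-4-methylpentan-2-one | Cc1c(O[Si](C(C)C)(C(C)C)C(C)C)ccc(C)c1C[C@H](C(C)(C)O[Si](C)(C)C(C)(C)C)C(=O)C=[N+]=[N-] | intermediate
22 | (3R)-4-[(tert-butyldimethylsilyl)oxy]-1-diazo-3-[(3-hydroxy-2,6-dimethylphenyl)methyl]-4-methylpentan-2-one | Cc1c(O)ccc(C)c1C[C@H](C(C)(C)O[Si](C)(C)C(C)(C)C)C(=O)C=[N+]=[N-] | intermediate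
23 | 11-[(tert-butyldimethylsilyl)oxy]-7αH,10β-eudesma-1,4-diene-3,8-dione | CC1=C2C[C@H](C(C)(C)O[Si](C)(C)C(C)(C)C)C(=O)C[C@@]2(C)C=CC1=O | intermediate
24 | 11-[(tert-butyldimethylsilyl)oxy]-7αH,10β-eudesm-4-ene-3,8-dione | CC1=C2C[C@H](C(C)(C)O[Si](C)(C)C(C)(C)C)C(=O)C[C@@]2(C)CCC1=O | intermediate
25 | 11-[(tert-butyldimethylsilyl)oxy]-4α-hydroperoxy-5α,7αH-eudesmane-3,8-dione | OO[C@]1(C)C(=O)CC[C@]2(C)CC(=O)[C@@H](C(C)(C)O[Si](C)(C)C(C)(C)C)C[C@H]21 | intermediate (not isolated)
26 | 11-[(tert-butyldimethylsilyl)oxy]-4α-hydroxy-5α,7αH-eudesmane-3,8-dione | O[C@]1(C)C(=O)CC[C@]2(C)CC(=O)[C@@H](C(C)(C)O[Si](C)(C)C(C)(C)C)C[C@H]21 | intermediate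
27 | 4α-acetoxy-11-[(tert-butyldimethylsilyl)oxy]-5α,7αH-eudesmane-3,8-dione | CC(=O)O[C@]1(C)C(=O)CC[C@]2(C)CC(=O)[C@@H](C(C)(C)O[Si](C)(C)C(C)(C)C)C[C@H]21 | intermediate
28 | 4α-acetoxy-11-[(tert-butyldimethylsilyl)oxy]-3β-hydroxy-5α,7αH-eudesman-8-one | CC(=O)O[C@]1(C)[C@@H](O)CC[C@]2(C)CC(=O)[C@@H](C(C)(C)O[Si](C)(C)C(C)(C)C)C[C@H]21 | intermediate
29 | tiglic acid, (E)-2-methylbut-2-enoic acid | C/C=C(\C)C(=O)O | starting material
30 | (E)-2-methylbut-2-en-1-ol | C/C=C(\C)CO | intermediate
31 | [(2R,3R)-2,3-dimethyloxiran-2-yl]methanol | OC[C@@]1(C)O[C@@H]1C | intermediate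
32 | (2S,3R)-2,3-dimethyloxirane-2-carboxylic acid | OC(=O)[C@@]1(C)O[C@@H]1C | intermediate
33 | (2S,3R)-2,3-dimethyloxirane-2-carboxylic 2,4,6-trichlorobenzoic anhydride | O=C(OC(=O)[C@@]1(C)O[C@@H]1C)c1c(Cl)cc(Cl)cc1Cl | intermediate (not isolated)
34 | 4α-acetoxy-11-[(tert-butyldimethylsilyl)oxy]-8-oxo-5α,7αH-eudesman-3β-yl (2S,3R)-2,3-dimethyloxirane-2-carboxylate | CC(=O)O[C@]1(C)[C@@H](OC(=O)[C@@]3(C)O[C@@H]3C)CC[C@]2(C)CC(=O)[C@@H](C(C)(C)O[Si](C)(C)C(C)(C)C)C[C@H]21 | intermediate
35 | 4α-acetoxy-11-hydroxy-8-oxo-5α,7αH-eudesman-3β-yl (2S,3R)-2,3-dimethyloxirane-2-carboxylate | CC(=O)O[C@]1(C)[C@@H](OC(=O)[C@@]3(C)O[C@@H]3C)CC[C@]2(C)CC(=O)[C@@H](C(C)(C)O)C[C@H]21 | intermediate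
36 | 4α-acetoxy-8-oxo-5α-eudesm-7(11)-en-3β-yl (2S,3R)-2,3-dimethyloxirane-2-carboxylate | CC(=O)O[C@]1(C)[C@@H](OC(=O)[C@@]3(C)O[C@@H]3C)CC[C@]2(C)CC(=O)C(=C(C)C)C[C@H]21 | intermediate
37 | 4α-acetoxy-11-hydroperoxy-8-oxo-5α-eudesm-6-en-3β-yl (2S,3R)-2,3-dimethyloxirane-2-carboxylate | CC(=O)O[C@]1(C)[C@@H](OC(=O)[C@@]3(C)O[C@@H]3C)CC[C@]2(C)CC(=O)C(C(C)(C)OO)=C[C@H]21 | intermediate (not isolated)
38 | 4α-acetoxy-11-hydroxy-8-oxo-5α-eudesm-6-en-3β-yl (2S,3R)-2,3-dimethyloxirane-2-carboxylate (CNP0219255.6) | CC(=O)O[C@]1(C)[C@@H](OC(=O)[C@@]2(C)O[C@@H]2C)CC[C@]2(C)CC(=O)C(C(C)(C)O)=C[C@H]21 | target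

## Step count and least certain steps

Total step count: 25. Longest linear sequence: 21 steps (steps 1–6, 8–18 and 22–25); step 7 and steps 19–21 are side branches.

Step 14 (key step). The most likely failure is incomplete facial discrimination at C10. Ring B has two trigonal carbons (C5 and C8), so a boat-like closure on the other face costs less than in a cyclohexane and may compete with the chair. The diazonium ion may also be intercepted by trifluoroacetate or by the C11 ether oxygen, and the dienone may rearrange to a phenol if contact with acid is long. Fallback, from 22: HBr (48% aq., Et2O, −10 °C) should convert the diazoketone into the bromomethyl ketone F1. Under high dilution with Cs2CO3 in MeCN the phenoxide of F1 should then alkylate through its para carbon, closing the same C9–C10 bond without acid and returning to 23. The base is kept weak so that C7 is not enolised before the ring closes.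

Step 16. Hydrogen may be delivered to C5 with poor face selectivity, giving some cis-fused product, and hydrogen-atom transfer to a tetrasubstituted enone may be slow. Fallback, from 24: Li in NH3/THF with one equivalent of t-BuOH reduces the enone to the trans-fused C3 enolate (thermodynamic protonation at C5) and the C8 ketone to its alkoxide; trapping with Me3SiCl/Et3N should give the bis(trimethylsilyl) compound F2. Rubottom oxidation of its enol ether (mCPBA, NaHCO3, from the α face) and mild acidic desilylation should give the 4α,8α-dihydroxy ketone F3. Oxidation of the secondary C8 hydroxyl with Dess–Martin periodinane returns to 26.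

Step 25. The ene reaction may abstract hydrogen from a C11 methyl group instead of C6, putting the hydroperoxide on C7, or the electron-poor alkene may react slowly and let the sensitiser bleach. Fallback, from 35 (steps 24 and 25 are bypassed): PhSeCl in EtOAc selenenylates through the more substituted enol to give the C7 phenylselanyl ketone F4. H2O2 with pyridine oxidises it to the selenoxide F5, which can only eliminate towards C6 because C11 carries no hydrogen, and so returns directly to 38.

Step 18. The acetyl group may migrate from the tertiary O4 to the new secondary O3 under the basic reduction conditions, and some reduction at C8 may occur. Fallback, from 26: NaBH4 reduction of the free ketol should give the 3β,4α-diol F5-free compound named diol F6. Yamaguchi esterification with 33 takes the secondary hydroxyl only and gives the hydroxy ester F7. Forced acetylation of the tertiary hydroxyl (Ac2O, DMAP, 50 °C) returns to 34.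

Step 8. Regio- or stereocontrol may be lost in the dienolate alkylation: γ-alkylation, reconjugation of the product with loss of C7, or slow SN2 at the doubly ortho-substituted benzylic bromide. Fallback: 3-hydroxy-3-methylbutanoic acid F8 is silylated (TBSOTf, then hydrolysis of the silyl ester) to the silyloxy acid F9, which is attached to 9 through its pivaloyl mixed anhydride to give imide F10. The sodium enolate of F10 is alkylated with 8 at −78 °C to the silyloxy imide F11, and LiOH/H2O2 cleavage returns to 19. This removes the α/γ question but is itself exposed to β-elimination of silanolate, so it is held in reserve.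

## Further compounds

F1 | step 14 | (3R)-1-bromo-4-[(tert-butyldimethylsilyl)oxy]-3-[(3-hydroxy-2,6-dimethylphenyl)methyl]-4-methylpentan-2-one | Cc1c(O)ccc(C)c1C[C@H](C(C)(C)O[Si](C)(C)C(C)(C)C)C(=O)CBr
F2 | step 16 | 11-[(tert-butyldimethylsilyl)oxy]-3,8α-bis(trimethylsilyloxy)-5α,7αH-eudesm-3-ene | CC1=C(O[Si](C)(C)C)CC[C@]2(C)C[C@H](O[Si](C)(C)C)[C@@H](C(C)(C)O[Si](C)(C)C(C)(C)C)C[C@H]21
F3 | step 16 | 11-[(tert-butyldimethylsilyl)oxy]-4α,8α-dihydroxy-5α,7αH-eudesman-3-one | O[C@]1(C)C(=O)CC[C@]2(C)C[C@H](O)[C@@H](C(C)(C)O[Si](C)(C)C(C)(C)C)C[C@H]21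
F4 | step 25 | 4α-acetoxy-11-hydroxy-8-oxo-7α-(phenylselanyl)-5α-eudesman-3β-yl (2S,3R)-2,3-dimethyloxirane-2-carboxylate | CC(=O)O[C@]1(C)[C@@H](OC(=O)[C@@]3(C)O[C@@H]3C)CC[C@]2(C)CC(=O)[C@@]([Se]c3ccccc3)(C(C)(C)O)C[C@H]21
F5 | step 25 | selenoxide of F4 | CC(=O)O[C@]1(C)[C@@H](OC(=O)[C@@]3(C)O[C@@H]3C)CC[C@]2(C)CC(=O)[C@@]([Se](=O)c3ccccc3)(C(C)(C)O)C[C@H]21
F6 | step 18 | 11-[(tert-butyldimethylsilyl)oxy]-3β,4α-dihydroxy-5α,7αH-eudesman-8-one | O[C@]1(C)[C@@H](O)CC[C@]2(C)CC(=O)[C@@H](C(C)(C)O[Si](C)(C)C(C)(C)C)C[C@H]21
F7 | step 18 | 11-[(tert-butyldimethylsilyl)oxy]-4α-hydroxy-8-oxo-5α,7αH-eudesman-3β-yl (2S,3R)-2,3-dimethyloxirane-2-carboxylate | O[C@]1(C)[C@@H](OC(=O)[C@@]3(C)O[C@@H]3C)CC[C@]2(C)CC(=O)[C@@H](C(C)(C)O[Si](C)(C)C(C)(C)C)C[C@H]21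
F8 | step 8 | 3-hydroxy-3-methylbutanoic acid | CC(C)(O)CC(=O)O
F9 | step 8 | 3-[(tert-butyldimethylsilyl)oxy]-3-methylbutanoic acid | CC(C)(CC(=O)O)O[Si](C)(C)C(C)(C)C
F10 | step 8 | (4R)-4-benzyl-3-{3-[(tert-butyldimethylsilyl)oxy]-3-methylbutanoyl}-1,3-oxazolidin-2-one | CC(C)(CC(=O)N1[C@H](Cc2ccccc2)COC1=O)O[Si](C)(C)C(C)(C)C
F11 | step 8 | (4R)-4-benzyl-3-[(2R)-3-[(tert-butyldimethylsilyl)oxy]-2-({2,6-dimethyl-3-[(triisopropylsilyl)oxy]phenyl}methyl)-3-methylbutanoyl]-1,3-oxazolidin-2-one | Cc1c(O[Si](C(C)C)(C(C)C)C(C)C)ccc(C)c1C[C@H](C(C)(C)O[Si](C)(C)C(C)(C)C)C(=O)N1[C@H](Cc2ccccc2)COC1=O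
A1 | alternative 1 | 2-[(benzyloxy)methyl]-3-(but-3-en-1-yl)-3-methylcyclohexan-1-one (benzyloxymethyl arm trans to the butenyl arm) | O=C1CCC[C@](C)(CCC=C)[C@H]1COCc1ccccc1
A2 | alternative 1 | 3-(but-3-en-1-yl)cyclohex-2-en-1-one | O=C1CCCC(CCC=C)=C1
A3 | alternative 2 | trans-fused 5α,10β-eudesm-7(11)-ene-3,8-dione | C[C@H]1C(=O)CC[C@]2(C)CC(=O)C(=C(C)C)C[C@H]21
A4 | alternative 3 | trans-decalin-fused isoxazoline (N on C8, O on C11) with 4α-acetoxy and 3β-(tert-butyldimethylsilyl)oxy groups | CC(=O)O[C@]1(C)[C@@H](O[Si](C)(C)C(C)(C)C)CC[C@]2(C)CC3=NOC(C)(C)[C@H]3C[C@H]21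
A5 | alternative 3 | ring A aldoxime with a 2-(hydroxyimino)ethyl arm on C10 and a prenyl arm on C5 | CC(=O)O[C@]1(C)[C@@H](O[Si](C)(C)C(C)(C)C)CC[C@](C)(CC=NO)[C@H]1CC=C(C)C
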